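A direct plan would condense a protected 2,4-dihydroxy-5-methoxybenzaldehyde with a protected 2,4-dihydroxyacetophenone to chalcone A1, move the aryl group from C-β to C-α with Tl(NO3)3, close the pyranone, and end by turning aryl propargyl ether A2 into the chromene by Claisen rearrangement. Its weakest steps would be:
(a) the protection, deprotection and reprotection of the four phenolic oxygens, about half of all steps, which would add no ring and no C–C bond;
(b) the oxidative 1,2-aryl shift, which would need a stoichiometric salt of toxic trivalent thallium on a ring that is itself easily oxidised;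
(c) the Claisen/electrocyclisation cascade near 185 °C, which would expose the fully assembled isoflavone to the harshest conditions of the plan almost at its end.

**Plan of the new route**
The retrosynthesis first removes the pyran C3=C4 bond (elimination at C-4), then cuts three bonds of ring B at once: C5'–C6', C1'–C2' and C2'–C3'.
Rings A and C (chromone 7) and a partly saturated ring D (carbene complex 16) come first; ring B is made last, between them, by Dötz benzannulation; ring D is dehydrated to the 2H-pyran afterwards.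
Enabling feature: in ring B, OH (C-2') and OMe (C-5') are para, C-6' is CH, and C-3'/C-4' are shared with the pyran, whose oxygen sits on C-4'. This is the pattern that CO, a methoxycarbene carbon, a terminal alkyne and an enol-ether alkene give.
The ring B oxygens arise differentiated, so ring B needs no protecting group, no aryl shift and no late high-temperature pericyclic step.

Key step: step 9

Remark: C-4 of the dihydropyran/chroman unit (compounds 12 to 19) is carried as a racemate; it becomes sp2 in step 10, and the target has no stereocentre.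

**Step 1**
Reactants: 1 1-(2,4-dihydroxyphenyl)ethan-1-one
Product: 2 1-[2-hydroxy-4-(methoxymethoxy)phenyl]ethan-1-one
Conditions: MOMCl (1.1 equiv), K2CO3 (1.5 equiv), acetone, rt
Reagents that add atoms: chloromethyl methyl ether, COCCl
Why: Williamson-type O-alkylation should take only the 4-OH, because the 2-OH is hydrogen-bonded to the ketone and much less nucleophilic.

**Step 2**
Reactants: 2 1-[2-hydroxy-4-(methoxymethoxy)phenyl]ethan-1-one
Product: 4 3-iodo-7-(methoxymethoxy)-4H-chromen-4-one, via enaminone 3 (not isolated)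
Conditions: Me2NCH(OMe)2 (2 equiv), 95 °C, 3 h; evaporate; I2 (1.5 equiv), pyridine (1 equiv), CHCl3, rt
Reagents that add atoms: N,N-dimethylformamide dimethyl acetal, COC(OC)N(C)C; iodine, II
Why: Condensation of the methyl ketone with the amide acetal gives enaminone 3, iodine attacks its α-carbon, the phenol adds to the iminium carbon and dimethylamine is lost (iodocyclisation of o-hydroxyaryl enaminones to 3-iodochromones).

**Step 3**
Reactants: 4 3-iodo-7-(methoxymethoxy)-4H-chromen-4-one; 5 ethynyltrimethylsilane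
Product: 6 7-(methoxymethoxy)-3-[(trimethylsilyl)ethynyl]-4H-chromen-4-one
Conditions: PdCl2(PPh3)2 (3 mol %), CuI (5 mol %), Et3N (3 equiv), THF, rt
Reagents that add atoms: none
Why: Sonogashira coupling of the vinylic C–I bond with the terminal alkyne should proceed at room temperature, and the tertiary amine base does not open the chromone.

**Step 4**
Reactants: 6 7-(methoxymethoxy)-3-[(trimethylsilyl)ethynyl]-4H-chromen-4-one
Product: 7 3-ethynyl-7-(methoxymethoxy)-4H-chromen-4-one
Conditions: Bu4NF (1.1 equiv), AcOH (1.2 equiv), THF, 0 °C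
Reagents that add atoms: none
Why: Fluoride-induced protodesilylation cleaves the alkynyl C–Si bond, and the acetic acid buffer keeps the medium non-basic so that C-2 of the chromone and the MOM ether are left alone.

**Step 5**
Reactants: 8 (E)-4-methoxybut-3-en-2-one; 9 acetone
Product: 11 2,2-dimethyl-2,3-dihydro-4H-pyran-4-one, via aldol adduct 10 (not isolated)
Conditions: LiN(SiMe3)2 (1.05 equiv), THF, −78 °C; 9 (1.5 equiv), −78 °C; aq NH4Cl; then CF3CO2H (cat.), CH2Cl2, rt
Reagents that add atoms: none
Why: The kinetic lithium enolate of the methyl ketone adds to acetone (aldol addition), and acid then drives 6-endo oxa-Michael addition of the tertiary alcohol to the β-methoxy enone with loss of methanol (addition–elimination) to the cyclic vinylogous ester.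

**Step 6**
Reactants: 11 2,2-dimethyl-2,3-dihydro-4H-pyran-4-one
Product: 12 2,2-dimethyl-3,4-dihydro-2H-pyran-4-ol (racemic)
Conditions: NaBH4 (1.0 equiv), CeCl3·7H2O (1.0 equiv), MeOH, −40 °C
Reagents that add atoms: none
Why: Luche reduction delivers hydride 1,2 to the vinylogous ester carbonyl and leaves the enol ether intact; the new C-4 centre is racemic and is erased in step 10.

**Step 7**
Reactants: 12 2,2-dimethyl-3,4-dihydro-2H-pyran-4-ol (racemic)
Product: 13 [(2,2-dimethyl-3,4-dihydro-2H-pyran-4-yl)oxy]tri(propan-2-yl)silane (racemic)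
Conditions: i-Pr3SiCl (1.2 equiv), imidazole (2.5 equiv), DMF, rt → 40 °C
Reagents that add atoms: chlorotri(propan-2-yl)silane, CC(C)[Si](Cl)(C(C)C)C(C)C
Why: Silylation of the secondary allylic alcohol with a triisopropylsilyl group gives an ether that tolerates t-BuLi and has no acidic Si–CH3 protons.

**Step 8**
Reactants: 13 [(2,2-dimethyl-3,4-dihydro-2H-pyran-4-yl)oxy]tri(propan-2-yl)silane (racemic)
Product: 16 pentacarbonyl{[2,2-dimethyl-4-(triisopropylsilyloxy)-3,4-dihydro-2H-pyran-6-yl](methoxy)methylidene}chromium (racemic), via vinyllithium 14 (not isolated), via lithium acylchromate 15 (not isolated)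
Conditions: t-BuLi (1.3 equiv), THF, −78 → 0 °C; Cr(CO)6 (1.1 equiv), Et2O, 0 °C → rt; evaporate; Me3OBF4 (1.5 equiv), CH2Cl2, 0 °C
Reagents that add atoms: hexacarbonylchromium, O=C=[Cr](=C=O)(=C=O)(=C=O)(=C=O)=C=O; trimethyloxonium tetrafluoroborate, C[O+](C)C.F[B-](F)(F)F
Why: The vinylic C–H next to the ring oxygen is lithiated as in silylated glycals, the vinyllithium adds to a CO ligand of Cr(CO)6, and O-methylation of the acylchromate with the Meerwein salt gives the alkenyl(methoxy)carbene complex (Fischer carbene synthesis).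

**Step 9**
Reactants: 7 3-ethynyl-7-(methoxymethoxy)-4H-chromen-4-one; 16 pentacarbonyl{[2,2-dimethyl-4-(triisopropylsilyloxy)-3,4-dihydro-2H-pyran-6-yl](methoxy)methylidene}chromium (racemic)
Product: 19 3-{5-hydroxy-8-methoxy-2,2-dimethyl-4-[(triisopropylsilyl)oxy]-3,4-dihydro-2H-chromen-6-yl}-7-(methoxymethoxy)-4H-chromen-4-one (racemic), via chromium-bound dienylketene 17 (not isolated), via tricarbonylchromium arene complex 18 (not isolated)
Conditions: 16 (1.2 equiv), THF (0.05 M), 50 °C, 12 h, Ar; then air, CH2Cl2, daylight, rt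
Reagents that add atoms: none
Why: This is a Dötz benzannulation: 16 loses one CO at 50 °C, the alkyne of 7 inserts into the Cr=C bond with its CH carbon bonding to the carbene carbon (C5'–C6'), a CO ligand inserts to give the chromium-bound dienylketene 17 (C1'–C2'), and 6π-electrocyclisation onto C-5 of the dihydropyran (C2'–C3') followed by enolisation gives the phenol as its Cr(CO)3 complex 18, which air and light decomplex. The closest known reaction type is the benzannulation of alkenyl(methoxy)carbene chromium complexes, dihydropyranyl and glycal-derived ones included, with terminal alkynes to give 4-methoxyphenols. Ring B is closed by the 6π-electrocyclisation of the dienylketene (overall a [3+2+1] assembly from three carbene-ligand carbons, two alkyne carbons and one CO), while rings A, C and D are untouched. No new stereocentre arises; racemic C-4 is carried along and removed in step 10. The step needs regioselective alkyne insertion, secured by the size difference between H and the chromonyl group of a terminal alkyne, which places the chromone next to the CO-derived C–OH and H next to C–OMe. It also needs chemoselectivity for the alkyne over the chromone C2=C3 bond and for phenol over cyclopentannulation products, secured by the low temperature (enone cyclopropanation needs much more heat) and by an alkenyl carbene bearing a β-hydrogen in an ether solvent.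

**Step 10**
Reactants: 19 3-{5-hydroxy-8-methoxy-2,2-dimethyl-4-[(triisopropylsilyl)oxy]-3,4-dihydro-2H-chromen-6-yl}-7-(methoxymethoxy)-4H-chromen-4-one (racemic)
Product: 21 3-(5-hydroxy-8-methoxy-2,2-dimethyl-2H-chromen-6-yl)-7-(methoxymethoxy)-4H-chromen-4-one, via ortho-quinone methide 20 (not isolated)
Conditions: TsOH·H2O (10 mol %), toluene (0.01 M), 60 °C
Reagents that add atoms: none
Why: Acid ionises the benzylic C–O bond ortho to the free phenol to ortho-quinone methide 20, which tautomerises by 1,5-hydrogen shift from C-3 to oxygen (net E1 loss of silanol) to the conjugated 2H-chromene, and high dilution suppresses quinone methide dimerisation.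

**Step 11**
Reactants: 21 3-(5-hydroxy-8-methoxy-2,2-dimethyl-2H-chromen-6-yl)-7-(methoxymethoxy)-4H-chromen-4-one
Product: 22 7-hydroxy-3-(5-hydroxy-8-methoxy-2,2-dimethyl-2H-chromen-6-yl)-4H-chromen-4-one (target)
Conditions: HCl (1.25 M in MeOH, 3 equiv), THF–MeOH (1:1), 40 °C
Reagents that add atoms: none
Why: Acid-catalysed acetal methanolysis removes the MOM group under mild conditions that 2,2-dimethylchromenes, the chromone and the aryl methyl ether are known to tolerate.

**Compound list**
1 | 1-(2,4-dihydroxyphenyl)ethan-1-one | CC(=O)c1ccc(O)cc1O | starting material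
2 | 1-[2-hydroxy-4-(methoxymethoxy)phenyl]ethan-1-one | CC(=O)c1ccc(OCOC)cc1O | intermediate
3 | (E)-3-(dimethylamino)-1-[2-hydroxy-4-(methoxymethoxy)phenyl]prop-2-en-1-one (enaminone, not isolated) | CN(C)/C=C/C(=O)c1ccc(OCOC)cc1O | intermediate
4 | 3-iodo-7-(methoxymethoxy)-4H-chromen-4-one | O=c1c(I)coc2cc(OCOC)ccc12 | intermediate
5 | ethynyltrimethylsilane | C#C[Si](C)(C)C | starting material
6 | 7-(methoxymethoxy)-3-[(trimethylsilyl)ethynyl]-4H-chromen-4-one | C[Si](C)(C)C#Cc1coc2cc(OCOC)ccc2c1=O | intermediate
7 | 3-ethynyl-7-(methoxymethoxy)-4H-chromen-4-one | C#Cc1coc2cc(OCOC)ccc2c1=O | intermediate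
8 | (E)-4-methoxybut-3-en-2-one | CO/C=C/C(C)=O | starting material
9 | acetone | CC(C)=O | starting material
10 | (E)-5-hydroxy-1-methoxy-5-methylhex-1-en-3-one (aldol adduct, not isolated) | CO/C=C/C(=O)CC(C)(C)O | intermediate
11 | 2,2-dimethyl-2,3-dihydro-4H-pyran-4-one | CC1(C)CC(=O)C=CO1 | intermediate
12 | 2,2-dimethyl-3,4-dihydro-2H-pyran-4-ol (racemic) | CC1(C)CC(O)C=CO1 | intermediate
13 | [(2,2-dimethyl-3,4-dihydro-2H-pyran-4-yl)oxy]tri(propan-2-yl)silane (racemic) | CC(C)[Si](OC1CC(C)(C)OC=C1)(C(C)C)C(C)C | intermediate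
14 | [2,2-dimethyl-4-(triisopropylsilyloxy)-3,4-dihydro-2H-pyran-6-yl]lithium (vinyllithium, not isolated) | [Li]C1=CC(O[Si](C(C)C)(C(C)C)C(C)C)CC(C)(C)O1 | intermediate
15 | lithium pentacarbonyl{[2,2-dimethyl-4-(triisopropylsilyloxy)-3,4-dihydro-2H-pyran-6-yl](oxido)methylidene}chromate (acylchromate, not isolated) | [Li+].[O-]C(C1=CC(O[Si](C(C)C)(C(C)C)C(C)C)CC(C)(C)O1)=[Cr](=C=O)(=C=O)(=C=O)(=C=O)=C=O | intermediate
16 | pentacarbonyl{[2,2-dimethyl-4-(triisopropylsilyloxy)-3,4-dihydro-2H-pyran-6-yl](methoxy)methylidene}chromium (racemic) | COC(C1=CC(O[Si](C(C)C)(C(C)C)C(C)C)CC(C)(C)O1)=[Cr](=C=O)(=C=O)(=C=O)(=C=O)=C=O | intermediate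
17 | Cr(CO)3 complex of (3E)-4-[2,2-dimethyl-4-(triisopropylsilyloxy)-3,4-dihydro-2H-pyran-6-yl]-4-methoxy-2-[7-(methoxymethoxy)-4-oxo-4H-chromen-3-yl]buta-1,3-dien-1-one (dienylketene, not isolated) | O=C=C(c1coc2cc(OCOC)ccc2c1=O)/C=C(\C1=CC(O[Si](C(C)C)(C(C)C)C(C)C)CC(C)(C)O1)OC.O=C=[Cr](=C=O)=C=O | intermediate
18 | Cr(CO)3 complex of compound 19, bound to ring B (not isolated) | COc1cc(-c2coc3cc(OCOC)ccc3c2=O)c(O)c2c1OC(C)(C)CC2O[Si](C(C)C)(C(C)C)C(C)C.O=C=[Cr](=C=O)=C=O | intermediate
19 | 3-{5-hydroxy-8-methoxy-2,2-dimethyl-4-[(triisopropylsilyl)oxy]-3,4-dihydro-2H-chromen-6-yl}-7-(methoxymethoxy)-4H-chromen-4-one (racemic) | COc1cc(-c2coc3cc(OCOC)ccc3c2=O)c(O)c2c1OC(C)(C)CC2O[Si](C(C)C)(C(C)C)C(C)C | intermediate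
20 | 3-(8-methoxy-2,2-dimethyl-5-oxo-2,3-dihydro-5H-chromen-6-yl)-7-(methoxymethoxy)-4H-chromen-4-one (ortho-quinone methide, not isolated) | O=C1C(c2coc3cc(OCOC)ccc3c2=O)=CC(OC)=C2OC(C)(C)CC=C12 | intermediate
21 | 3-(5-hydroxy-8-methoxy-2,2-dimethyl-2H-chromen-6-yl)-7-(methoxymethoxy)-4H-chromen-4-one | COc1cc(-c2coc3cc(OCOC)ccc3c2=O)c(O)c2c1OC(C)(C)C=C2 | intermediate
22 | 7-hydroxy-3-(5-hydroxy-8-methoxy-2,2-dimethyl-2H-chromen-6-yl)-4H-chromen-4-one | COc1cc(-c2coc3cc(O)ccc3c2=O)c(O)c2c1OC(C)(C)C=C2 | target

**Step count and risks**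
Total step count: 11. Longest linear sequence: 7 steps (steps 1 to 4, then 9 to 11; the branch through steps 5 to 8 is equally long).

Steps most likely to fail:

1. Step 9 (benzannulation). The chromium carbene may react at the electron-poor C2=C3 bond of the chromone or take up a second alkyne, CO insertion may be bypassed so that five-membered-ring products form, and the benzylic silyloxy group may be lost from the chromium-complexed phenol. The fallback sets out from 16 and 4 and comes back at 19. Complex 16 would be benzannulated under the same conditions with commercial 2-ethynyl-4,4,5,5-tetramethyl-1,3,2-dioxaborolane, a small alkyne without a second reactive site. This should give the arylboronate 8-methoxy-2,2-dimethyl-6-(4,4,5,5-tetramethyl-1,3,2-dioxaborolan-2-yl)-4-[(triisopropylsilyl)oxy]-3,4-dihydro-2H-chromen-5-ol F1, with boron next to the new OH. Suzuki–Miyaura coupling of F1 with iodochromone 4 (PdCl2(dppf), K3PO4, dioxane–H2O, 80 °C) would then form the C3–C1' bond and give 19.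

2. Step 8 (carbene complex). t-BuLi may deprotonate the allylic C-4–H or expel the silyloxy group instead of metalating C-6, and the hindered acylchromate may be O-methylated incompletely. The fallback sets out from alkyne 7 and comes back at 21; it leaves out the allylic oxygen and introduces the C3=C4 bond by dehydrogenation instead of elimination.
   - 2,2-Dimethyl-3,4-dihydro-2H-pyran F2 (from acrolein and 2-methylpropene by thermal hetero-Diels–Alder reaction) would be converted as in step 8 into pentacarbonyl[(2,2-dimethyl-3,4-dihydro-2H-pyran-6-yl)(methoxy)methylidene]chromium F3.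
   - Benzannulation of F3 with 7 as in step 9 would give the chroman phenol 3-(5-hydroxy-8-methoxy-2,2-dimethyl-3,4-dihydro-2H-chromen-6-yl)-7-(methoxymethoxy)-4H-chromen-4-one F4.
   - Acetylation (Ac2O, Et3N, DMAP) to 8-methoxy-6-[7-(methoxymethoxy)-4-oxo-4H-chromen-3-yl]-2,2-dimethyl-3,4-dihydro-2H-chromen-5-yl acetate F5 would block oxidative cyclisation of the phenol onto C-2 of the chromone.
   - DDQ (dioxane, reflux) would dehydrogenate C3–C4 to 8-methoxy-6-[7-(methoxymethoxy)-4-oxo-4H-chromen-3-yl]-2,2-dimethyl-2H-chromen-5-yl acetate F6, and K2CO3 in MeOH at 0 °C would give 21.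

3. Step 4 (desilylation). Fluoride or adventitious alkoxide may add to C-2 of the alkynyl chromone and open the pyranone ring. The fallback sets out from 4 and comes back at 7: Stille coupling of 4 with commercial tributyl(ethynyl)stannane (Pd(PPh3)4, zerovalent palladium, toluene, 80 °C) would give 7 directly without a desilylation; it makes no new compound.

**Further compounds**
F1 | step 9 | 8-methoxy-2,2-dimethyl-6-(4,4,5,5-tetramethyl-1,3,2-dioxaborolan-2-yl)-4-[(triisopropylsilyl)oxy]-3,4-dihydro-2H-chromen-5-ol (racemic) | COc1cc(B2OC(C)(C)C(C)(C)O2)c(O)c2c1OC(C)(C)CC2O[Si](C(C)C)(C(C)C)C(C)C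
F2 | step 8 | 2,2-dimethyl-3,4-dihydro-2H-pyran | CC1(C)CCC=CO1
F3 | step 8 | pentacarbonyl[(2,2-dimethyl-3,4-dihydro-2H-pyran-6-yl)(methoxy)methylidene]chromium | COC(C1=CCCC(C)(C)O1)=[Cr](=C=O)(=C=O)(=C=O)(=C=O)=C=O
F4 | step 8 | 3-(5-hydroxy-8-methoxy-2,2-dimethyl-3,4-dihydro-2H-chromen-6-yl)-7-(methoxymethoxy)-4H-chromen-4-one | COc1cc(-c2coc3cc(OCOC)ccc3c2=O)c(O)c2c1OC(C)(C)CC2
F5 | step 8 | 8-methoxy-6-[7-(methoxymethoxy)-4-oxo-4H-chromen-3-yl]-2,2-dimethyl-3,4-dihydro-2H-chromen-5-yl acetate | COc1cc(-c2coc3cc(OCOC)ccc3c2=O)c(OC(C)=O)c2c1OC(C)(C)CC2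
F6 | step 8 | 8-methoxy-6-[7-(methoxymethoxy)-4-oxo-4H-chromen-3-yl]-2,2-dimethyl-2H-chromen-5-yl acetate | COc1cc(-c2coc3cc(OCOC)ccc3c2=O)c(OC(C)=O)c2c1OC(C)(C)C=C2
F0 | step 4 | none | none
A1 | direct plan | (E)-3-[4-(benzyloxy)-5-methoxy-2-(methoxymethoxy)phenyl]-1-[2-hydroxy-4-(methoxymethoxy)phenyl]prop-2-en-1-one | O=C(/C=C/c1cc(OC)c(OCc2ccccc2)cc1OCOC)c1ccc(OCOC)cc1O
A2 | direct plan | 3-{5-methoxy-2-(methoxymethoxy)-4-[(2-methylbut-3-yn-2-yl)oxy]phenyl}-7-(methoxymethoxy)-4H-chromen-4-one | O=c1c(-c2cc(OC)c(OC(C)(C)C#C)cc2OCOC)coc2cc(OCOC)ccc12
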